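**Retrosynthetic overview**
1. Locants (own): C1′ side-chain carbinol; C4, C8 piperidine CH next to N (C4 bears the side chain); cyclopentane C9 (CH), C10 (CHMe), C11 (CHOH), C12 (spiro C), C13 (C–OH); C14–C16 azepane CH2.
2. 41 ⇐ desilylation; piperidine ⇐ all-cis hydrogenation of pyrido[1,2-a]azepinium salt 38 (sets C4, C8); azepane ⇐ N-alkylation of the pyridine by its own C16 mesylate.
3. Cyclopentane ⇐ one operation on pyridine N-oxide 28 and propenyliodonium salt 31: O-alkenylation, anhydrobase formation, [3,3] shift (C9–C10), vinylogous aldol (C11–C12).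
4. Enabling feature: N is bonded to C8, C8 carries the cyclopentane CH (C9), and C11 is a carbinol. At the pyridine level N–C8–C9H2 is a picolyl unit; its N-oxide oxygen becomes the C11 oxygen through the array C9=C8–N–O–C11=C10, and the butenolide C–H at C12 traps the aldehyde that is released.
5. 28 ⇐ tetronate annulation on aldehyde 20 ⇐ chelate-controlled picolyl addition to ynone 14 (sacrificial glycerate centre sets C13; the alkyne is the masked C14–C15). Ring order: pyridine (bought), butenolide, cyclopentane, azepane, piperidine (dearomatisation).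

Key step: step 13

Remark: the butenolide carbon C12 in 27, 28 and 32–34 is a mixture of epimers (left undefined in the SMILES); it becomes planar in step 13.

**Step 1**
Reactants: 1 6-methylpyridine-2-carbonitrile; 2 ethylmagnesium bromide
Product: 4 1-(6-methylpyridin-2-yl)propan-1-one, via magnesium ketimide 3 (not isolated)
Conditions: EtMgBr, THF, 0 °C; then 2 M HCl
Reagents that add atoms: water, O
Why: Grignard addition to a nitrile stops at the N-magnesio ketimine, which is hydrolysed to the ketone on acidic work-up.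

**Step 2**
Reactants: 4 1-(6-methylpyridin-2-yl)propan-1-one
Product: 5 (R)-1-(6-methylpyridin-2-yl)propan-1-ol
Conditions: RuCl(p-cymene)[(R,R)-TsDPEN] (cat.), HCO2H–Et3N (5:2), 30 °C
Reagents that add atoms: none
Why: Noyori asymmetric transfer hydrogenation of a 2-acylpyridine, in which the (R,R)-ligand should deliver hydride to the face that gives the (R)-carbinol (C1′).

**Step 3**
Reactants: 5 (R)-1-(6-methylpyridin-2-yl)propan-1-ol
Product: 6 2-[(R)-1-(tert-butyldimethylsilyloxy)propyl]-6-methylpyridine
Conditions: TBSCl, imidazole, DMF, 23 °C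
Reagents that add atoms: tert-butyldimethylsilyl chloride, CC(C)(C)[Si](C)(C)Cl
Why: Standard silylation of a secondary alcohol; the ether survives the organometallic, oxidative and hydrogenation steps that follow.

**Step 4**
Reactants: 7 methyl (S)-2,2-dimethyl-1,3-dioxolane-4-carboxylate; 8 N,O-dimethylhydroxylamine hydrochloride
Product: 10 (S)-N-methoxy-N,2,2-trimethyl-1,3-dioxolane-4-carboxamide, via chloromagnesium amide 9 (not isolated)
Conditions: iPrMgCl, THF, −20 °C
Reagents that add atoms: none
Why: Weinreb amide formation from an ester through the magnesium amide, which should leave the α-stereocentre untouched at low temperature.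

**Step 5**
Reactants: 11 benzyl prop-2-ynyl ether; 10 (S)-N-methoxy-N,2,2-trimethyl-1,3-dioxolane-4-carboxamide
Product: 14 (S)-4-(benzyloxy)-1-(2,2-dimethyl-1,3-dioxolan-4-yl)but-2-yn-1-one, via lithium acetylide 12 (not isolated), via tetrahedral lithium adduct 13 (not isolated)
Conditions: n-BuLi, THF, −78 °C; then 10, −78 °C; cold aq. NaHSO4 quench
Reagents that add atoms: none
Why: Acylation of a lithium acetylide by a Weinreb amide (ynone synthesis), in which the chelated tetrahedral adduct prevents over-addition and the cold acidic quench prevents conjugate addition of the liberated amine.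

**Step 6**
Reactants: 6 2-[(R)-1-(tert-butyldimethylsilyloxy)propyl]-6-methylpyridine; 14 (S)-4-(benzyloxy)-1-(2,2-dimethyl-1,3-dioxolan-4-yl)but-2-yn-1-one
Product: 17 (2R)-5-(benzyloxy)-1-{6-[(1R)-1-(tert-butyldimethylsilyloxy)propyl]pyridin-2-yl}-2-[(4S)-2,2-dimethyl-1,3-dioxolan-4-yl]pent-3-yn-2-ol, via picolyllithium 15 (not isolated), via picolylmagnesium bromide 16 (not isolated)
Conditions: n-BuLi, THF, −78 °C; MgBr2·OEt2, −78 °C; then 14, −78 °C; aq. NH4Cl
Reagents that add atoms: none
Why: Lateral lithiation of the 6-methyl group, transmetalation to magnesium and 1,2-addition to the non-enolisable ynone under Cram chelate control (magnesium bridges the ketone oxygen and the adjacent dioxolane oxygen, attack on the face of the dioxolane C–H) should set the quaternary carbinol C13, the dioxolane carbon being a sacrificial stereocentre that is excised in step 8.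

**Step 7**
Reactants: 17 tertiary propargylic alcohol
Product: 18 tert-butyldimethylsilyl ether of 17 at the tertiary hydroxyl
Conditions: TBSOTf, 2,6-lutidine, CH2Cl2, 0 to 23 °C
Reagents that add atoms: tert-butyldimethylsilyl trifluoromethanesulfonate, CC(C)(C)[Si](C)(C)OS(=O)(=O)C(F)(F)F
Why: Silyl triflate silylation of a tertiary propargylic alcohol, which blocks glycol cleavage at C13 in step 8 and retro-aldol cleavage later.

**Step 8**
Reactants: 18 bis-silyl ether acetonide
Product: 20 (2R)-5-(benzyloxy)-2-(tert-butyldimethylsilyloxy)-2-({6-[(1R)-1-(tert-butyldimethylsilyloxy)propyl]pyridin-2-yl}methyl)pent-3-ynal, via diol 19 (not isolated)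
Conditions: H5IO6, EtOAc, 23 °C
Reagents that add atoms: none
Why: Periodic acid hydrolyses the terminal acetonide and cleaves the resulting glycol in one pot, and the aldehyde cannot epimerise because its α-carbon is quaternary.

**Step 9**
Reactants: 21 methyl propanoate; 22 methyl formate
Product: 24 methyl (E)-3-methoxy-2-methylprop-2-enoate, via sodium enolate 23 (not isolated)
Conditions: NaH, THF, 0 to 23 °C; then Me2SO4, DMF, 23 °C
Reagents that add atoms: dimethyl sulfate, COS(=O)(=O)OC
Why: Crossed Claisen formylation followed by O-methylation of the formyl ester enolate, which should give the thermodynamically preferred E enol ether.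

**Step 10**
Reactants: 24 methyl (E)-3-methoxy-2-methylprop-2-enoate; 20 aldehyde
Product: 27 5-[(2R)-5-(benzyloxy)-2-(tert-butyldimethylsilyloxy)-1-{6-[(1R)-1-(tert-butyldimethylsilyloxy)propyl]pyridin-2-yl}pent-3-yn-2-yl]-4-methoxy-3-methylfuran-2(5H)-one, via lithioacrylate 25 (not isolated), via lithium alkoxide adduct 26 (not isolated)
Conditions: LiN(iPr)2, THF, −78 °C; then 20, −78 to −20 °C; aq. NH4Cl
Reagents that add atoms: none
Why: Tetronate annulation with a β-lithiated β-methoxyacrylate: the vinyllithium (lithium cis to the ester) adds to the aldehyde and the alkoxide lactonises onto the cis ester, giving both C12 epimers, which are erased in step 13.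

**Step 11**
Reactants: 27 butenolide pyridine
Product: 28 pyridine N-oxide of 27
Conditions: mCPBA, CH2Cl2, 0 to 23 °C
Reagents that add atoms: 3-chloroperbenzoic acid, OOC(=O)c1cccc(Cl)c1
Why: Peracid N-oxidation of a 2,6-dialkylpyridine, in which the alkyne and the push-pull butenolide alkene should stay untouched; this oxygen ends as the C11 hydroxyl.

**Step 12**
Reactants: 29 potassium (E)-prop-1-enyltrifluoroborate; 30 1-(difluoroiodo)-4-methylbenzene
Product: 31 (E)-(4-methylphenyl)(prop-1-enyl)iodonium tetrafluoroborate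
Conditions: MeCN, −40 to 23 °C
Reagents that add atoms: none
Why: Boron-to-iodine alkenyl transfer from an alkenyltrifluoroborate to an aryl iodine difluoride, a known route to alkenyl(aryl)iodonium tetrafluoroborates with retention of the E geometry.

**Step 13**
Reactants: 28 pyridine N-oxide; 31 (E)-(4-methylphenyl)(prop-1-enyl)iodonium tetrafluoroborate
Product: 35 cyclopentanol (pyridyl at C9 trans to the C10 methyl; methyl cis to the C11 hydroxyl; hydroxyl trans to the lactone oxygen at C12; lactone oxygen cis to the C13 silyloxy group), via N-propenyloxypyridinium salt 32 (not isolated), via anhydrobase 33 (not isolated), via aldehyde 34 (not isolated)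
Conditions: 31, CH2Cl2, 0 to 23 °C; then 2-tert-butyl-1,1,3,3-tetramethylguanidine, MeCN, −40 to 0 °C
Reagents that add atoms: none
Why: Proposed new method: the N-oxide oxygen of 28 displaces the iodane from 31 at the vinylic carbon (in-plane vinylic SN2 with inversion, as known for amide and carboxylate oxygens) to give the Z enol ether salt 32; the hindered guanidine removes a proton from the only ring-bound CH2 to give anhydrobase 33, whose C9=C8–N–O–C11=C10 array undergoes a [3,3]-sigmatropic shift, driven by cleavage of the weak N–O bond and rearomatisation, that forms C9–C10 and releases aldehyde 34; the same base then closes the cyclopentane by a 5-(enolexo)-exo-trig vinylogous aldol addition of the butenolide C–H (C12) to C11. The closest known reactions are the Boekelheide rearrangement, the base-induced [3,3] shift of N-aryloxy-2-picolinium salts, the [3,3] shift of O-vinyl N-vinyl hydroxylamines in the Trofimov pyrrole synthesis, and amine-promoted direct vinylogous aldol additions of butenolides. The C9/C10 pair should arise from a chair transition state with the C13 branch pseudo-equatorial (E anhydrobase) and the Z enol ether, and C10 stays correctable because it is alpha to the aldehyde until the ring closes. The face at C9 is set by C13: the rod-like alkynyl group should take the position eclipsing the exocyclic C=C, the new bond should form anti to the bulky butenolide-bearing carbon, and the C–O bond lies outside. In the aldol the planar dienolate should turn its C–OMe edge toward the slim alkynyl group and its ring oxygen toward the silyloxy group (C12), and an open transition state with the aldehyde C=O anti to the ring C–O dipole should put the new hydroxyl cis to the methyl group and within hydrogen-bond distance of the methoxy oxygen (C11). The step needs proton loss at the CH2 and not at the CH(OTBS) on the other side of nitrogen, which the congestion of that methine and the strain of its anhydrobase should secure, and it needs the aldol to outrun loss of silanolate from the dienolate, which low temperature and a weak base should secure.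

**Step 14**
Reactants: 35 cyclopentanol
Product: 36 diol (alkyne reduced to CH2CH2, benzyl ether cleaved to the primary alcohol at C16)
Conditions: H2 (1 atm), Pd(OH)2/C, EtOAc–AcOH, 23 °C
Reagents that add atoms: none
Why: Alkyne hydrogenation and benzyl ether hydrogenolysis in one operation, with acetic acid protonating the pyridine so that it does not poison debenzylation; the pyridine ring and the tetrasubstituted butenolide alkene should not be reduced under these conditions.

**Step 15**
Reactants: 36 diol
Product: 38 pyrido[1,2-a]azepinium methanesulfonate, via primary mesylate 37 (not isolated)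
Conditions: MsCl, Et3N, CH2Cl2, −20 °C; then MeCN, 70 °C
Reagents that add atoms: methanesulfonyl chloride, CS(=O)(=O)Cl
Why: Selective mesylation of the primary alcohol (the secondary one is flanked by the spiro centre) followed by intramolecular Menshutkin N-alkylation of the pyridine, a 7-exo-tet closure of the azepane ring.

**Step 16**
Reactants: 38 pyridinium methanesulfonate
Product: 40 bis-silyl ether of the target, via piperidinium methanesulfonate 39 (not isolated)
Conditions: H2 (4 atm), PtO2, MeOH, 23 °C; then aq. NaHCO3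
Reagents that add atoms: none
Why: Heterogeneous hydrogenation of a pyridinium ring delivers all hydrogens to one face, which gives the cis relationship of C4–H and C8–H; adsorption should occur on the face of C9–H, opposite to the C13 silyloxy group, so that C8–H ends cis to C9–H.

**Step 17**
Reactants: 40 bis-silyl ether
Product: 41 CNP0267781.1
Conditions: HF·pyridine, THF, 0 to 40 °C
Reagents that add atoms: none
Why: Fluoride-mediated cleavage of both silyl ethers under acidic conditions, which avoids base-induced retro-aldol opening at C12–C13 or C11–C12.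

**Compound list**
1 | 6-methylpyridine-2-carbonitrile | Cc1cccc(C#N)n1 | starting material
2 | ethylmagnesium bromide | CC[Mg]Br | starting material
3 | bromomagnesium salt of 1-(6-methylpyridin-2-yl)propan-1-imine | CCC(=N[Mg]Br)c1cccc(C)n1 | intermediate
4 | 1-(6-methylpyridin-2-yl)propan-1-one | CCC(=O)c1cccc(C)n1 | intermediate
5 | (R)-1-(6-methylpyridin-2-yl)propan-1-ol | CC[C@@H](O)c1cccc(C)n1 | intermediate
6 | 2-[(R)-1-(tert-butyldimethylsilyloxy)propyl]-6-methylpyridine | CC[C@@H](O[Si](C)(C)C(C)(C)C)c1cccc(C)n1 | intermediate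
7 | methyl (S)-2,2-dimethyl-1,3-dioxolane-4-carboxylate | COC(=O)[C@@H]1COC(C)(C)O1 | starting material
8 | N,O-dimethylhydroxylamine hydrochloride | CNOC.Cl | starting material
9 | chloromagnesium N-methoxy-N-methylamide | CON(C)[Mg]Cl | intermediate
10 | (S)-N-methoxy-N,2,2-trimethyl-1,3-dioxolane-4-carboxamide | CON(C)C(=O)[C@@H]1COC(C)(C)O1 | intermediate
11 | benzyl prop-2-ynyl ether | C#CCOCc1ccccc1 | starting material
12 | lithium 3-(benzyloxy)prop-1-ynide | [Li]C#CCOCc1ccccc1 | intermediate
13 | lithium alkoxide of the tetrahedral adduct of 12 and 10 | CON(C)C(O[Li])(C#CCOCc1ccccc1)[C@@H]1COC(C)(C)O1 | intermediate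
14 | (S)-4-(benzyloxy)-1-(2,2-dimethyl-1,3-dioxolan-4-yl)but-2-yn-1-one | O=C(C#CCOCc1ccccc1)[C@@H]1COC(C)(C)O1 | intermediate
15 | {6-[(R)-1-(tert-butyldimethylsilyloxy)propyl]pyridin-2-yl}methyllithium | CC[C@@H](O[Si](C)(C)C(C)(C)C)c1cccc(C[Li])n1 | intermediate
16 | {6-[(R)-1-(tert-butyldimethylsilyloxy)propyl]pyridin-2-yl}methylmagnesium bromide | CC[C@@H](O[Si](C)(C)C(C)(C)C)c1cccc(C[Mg]Br)n1 | intermediate
17 | (2R)-5-(benzyloxy)-1-{6-[(1R)-1-(tert-butyldimethylsilyloxy)propyl]pyridin-2-yl}-2-[(4S)-2,2-dimethyl-1,3-dioxolan-4-yl]pent-3-yn-2-ol | CC[C@@H](O[Si](C)(C)C(C)(C)C)c1cccc(n1)C[C@@](O)(C#CCOCc1ccccc1)[C@@H]1COC(C)(C)O1 | intermediate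
18 | tert-butyldimethylsilyl ether of 17 at the tertiary hydroxyl | CC[C@@H](O[Si](C)(C)C(C)(C)C)c1cccc(n1)C[C@@](O[Si](C)(C)C(C)(C)C)(C#CCOCc1ccccc1)[C@@H]1COC(C)(C)O1 | intermediate
19 | (2S,3R)-6-(benzyloxy)-3-(tert-butyldimethylsilyloxy)-3-({6-[(1R)-1-(tert-butyldimethylsilyloxy)propyl]pyridin-2-yl}methyl)hex-4-yne-1,2-diol | CC[C@@H](O[Si](C)(C)C(C)(C)C)c1cccc(n1)C[C@@](O[Si](C)(C)C(C)(C)C)(C#CCOCc1ccccc1)[C@@H](O)CO | intermediate
20 | (2R)-5-(benzyloxy)-2-(tert-butyldimethylsilyloxy)-2-({6-[(1R)-1-(tert-butyldimethylsilyloxy)propyl]pyridin-2-yl}methyl)pent-3-ynal | CC[C@@H](O[Si](C)(C)C(C)(C)C)c1cccc(n1)C[C@@](O[Si](C)(C)C(C)(C)C)(C#CCOCc1ccccc1)C=O | intermediate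
21 | methyl propanoate | CCC(=O)OC | starting material
22 | methyl formate | COC=O | starting material
23 | sodium enolate of methyl 2-formylpropanoate | COC(=O)C(C)=C[O-].[Na+] | intermediate
24 | methyl (E)-3-methoxy-2-methylprop-2-enoate | CO/C=C(\C)C(=O)OC | intermediate
25 | methyl (E)-3-lithio-3-methoxy-2-methylprop-2-enoate | CO/C([Li])=C(\C)C(=O)OC | intermediate
26 | lithium alkoxide from addition of 25 to 20 (carbinol carbon cis to the ester) | CC[C@@H](O[Si](C)(C)C(C)(C)C)c1cccc(n1)C[C@@](O[Si](C)(C)C(C)(C)C)(C#CCOCc1ccccc1)C(O[Li])/C(OC)=C(/C)C(=O)OC | intermediate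
27 | 5-[(2R)-5-(benzyloxy)-2-(tert-butyldimethylsilyloxy)-1-{6-[(1R)-1-(tert-butyldimethylsilyloxy)propyl]pyridin-2-yl}pent-3-yn-2-yl]-4-methoxy-3-methylfuran-2(5H)-one (both C5 epimers) | CC[C@@H](O[Si](C)(C)C(C)(C)C)c1cccc(n1)C[C@@](O[Si](C)(C)C(C)(C)C)(C#CCOCc1ccccc1)C1OC(=O)C(C)=C1OC | intermediate
28 | pyridine N-oxide of 27 | CC[C@@H](O[Si](C)(C)C(C)(C)C)c1cccc([n+]1[O-])C[C@@](O[Si](C)(C)C(C)(C)C)(C#CCOCc1ccccc1)C1OC(=O)C(C)=C1OC | intermediate
29 | potassium (E)-prop-1-enyltrifluoroborate | C/C=C/[B-](F)(F)F.[K+] | starting material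
30 | 1-(difluoroiodo)-4-methylbenzene | Cc1ccc(I(F)F)cc1 | starting material
31 | (E)-(4-methylphenyl)(prop-1-enyl)iodonium tetrafluoroborate | C/C=C/[I+]c1ccc(C)cc1.F[B-](F)(F)F | intermediate
32 | N-[(Z)-prop-1-enyloxy]pyridinium tetrafluoroborate derived from 28 | CC[C@@H](O[Si](C)(C)C(C)(C)C)c1cccc([n+]1O/C=C\C)C[C@@](O[Si](C)(C)C(C)(C)C)(C#CCOCc1ccccc1)C1OC(=O)C(C)=C1OC.F[B-](F)(F)F | intermediate
33 | anhydrobase of 32: 2-alkylidene-1-[(Z)-prop-1-enyloxy]-1,2-dihydropyridine with E exocyclic C=C (C13 trans to N) | CC[C@@H](O[Si](C)(C)C(C)(C)C)C1=CC=C/C(=C\[C@@](O[Si](C)(C)C(C)(C)C)(C#CCOCc2ccccc2)C2OC(=O)C(C)=C2OC)N1O/C=C\C | intermediate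
34 | aldehyde from the [3,3] shift: 2-pyridyl-CH(C9)–CH(CH3)(C10)–CHO with C9 and C10 as in the target | CC[C@@H](O[Si](C)(C)C(C)(C)C)c1cccc(n1)[C@@H]([C@H](C)C=O)[C@@](O[Si](C)(C)C(C)(C)C)(C#CCOCc1ccccc1)C1OC(=O)C(C)=C1OC | intermediate
35 | spiro butenolide cyclopentanol: 9-(2-pyridyl), 10-methyl, 11-hydroxy, 13-silyloxy-13-alkynyl; relative configuration as in the target | CC[C@@H](O[Si](C)(C)C(C)(C)C)c1cccc(n1)[C@H]1[C@H](C)[C@H](O)[C@@]2(OC(=O)C(C)=C2OC)[C@]1(O[Si](C)(C)C(C)(C)C)C#CCOCc1ccccc1 | intermediate
36 | diol: 35 with the C13 side chain reduced and debenzylated to 3-hydroxypropyl | CC[C@@H](O[Si](C)(C)C(C)(C)C)c1cccc(n1)[C@H]1[C@H](C)[C@H](O)[C@@]2(OC(=O)C(C)=C2OC)[C@]1(O[Si](C)(C)C(C)(C)C)CCCO | intermediate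
37 | primary methanesulfonate of 36 | CC[C@@H](O[Si](C)(C)C(C)(C)C)c1cccc(n1)[C@H]1[C@H](C)[C@H](O)[C@@]2(OC(=O)C(C)=C2OC)[C@]1(O[Si](C)(C)C(C)(C)C)CCCOS(C)(=O)=O | intermediate
38 | tetracyclic pyrido[1,2-a]azepinium methanesulfonate (N bonded to C16) | CC[C@@H](O[Si](C)(C)C(C)(C)C)c1cccc2[C@H]3[C@H](C)[C@H](O)[C@@]4(OC(=O)C(C)=C4OC)[C@]3(O[Si](C)(C)C(C)(C)C)CCC[n+]12.CS(=O)(=O)[O-] | intermediate
39 | piperidinium methanesulfonate of 40 | CC[C@@H](O[Si](C)(C)C(C)(C)C)[C@H]1CCC[C@H]2[C@H]3[C@H](C)[C@H](O)[C@@]4(OC(=O)C(C)=C4OC)[C@]3(O[Si](C)(C)C(C)(C)C)CCC[NH+]12.CS(=O)(=O)[O-] | intermediate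
40 | target with tert-butyldimethylsilyl ethers at the C1′ and C13 oxygens | CC[C@@H](O[Si](C)(C)C(C)(C)C)[C@H]1CCC[C@H]2[C@H]3[C@H](C)[C@H](O)[C@@]4(OC(=O)C(C)=C4OC)[C@]3(O[Si](C)(C)C(C)(C)C)CCCN12 | intermediate
41 | CNP0267781.1 | CC[C@@H](O)[C@H]1CCC[C@H]2[C@H]3[C@H](C)[C@H](O)[C@@]4(OC(=O)C(C)=C4OC)[C@]3(O)CCCN12 | target

**Summary**
Total step count: 17.
Longest linear sequence: 13 steps (steps 1, 2, 3, 6, 7, 8, 10, 11, 13, 14, 15, 16, 17).

**Steps most likely to fail**

Step 13 (Proposed new method). The hindered N-oxide may be alkenylated slowly. Proton loss may occur on the wrong side of nitrogen. The shift may take the wrong face at C9. The dienolate may lose silanolate before it closes the ring. Fallback with known reactions, from 27 back to 35: pyridine 27 is N-alkylated with (E)-crotyl bromide (MeCN, 60 °C) to pyridinium bromide F1. Potassium tert-butoxide gives anhydrobase F2, which undergoes the 3-aza-Cope rearrangement to homoallylic pyridine F3. Lemieux–Johnson cleavage (OsO4 cat., NaIO4, 2,6-lutidine) gives aldehyde F4, the C10 epimer of 34. Under the guanidine base of step 13, F4 should equilibrate with 34 by enolisation and close to 35.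

Step 15. N-alkylation of a nitrogen flanked by two branched α-substituents may be slow, so that elimination or intermolecular alkylation takes over. Fallback, from 36 back to 40: the order of the last two ring closures is reversed. Diol 36 is hydrogenated as its hydrochloride (H2, PtO2, AcOH) to cis-2,6-disubstituted piperidine F5. The far more nucleophilic secondary amine is then closed onto C16 with PPh3, CBr4 and Et3N by way of bromide F6, which gives 40 directly.

Step 6. Weak chelation may erode the facial selectivity at C13, and the ynone may suffer conjugate addition. Fallback, from 15 back to 17: the two carbon–carbon bonds at C13 are made in the opposite order. Picolyllithium 15 is acylated with Weinreb amide 10 to ketone F7. Cerium acetylide F8 (from 12 and CeCl3, THF, −78 °C) then adds under Felkin–Anh control (dioxolane C–O anti to the nucleophile), which should lead to the same carbinol 17.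

**Further compounds**
F1 | step 13 | N-[(E)-but-2-enyl]pyridinium bromide of 27 | CC[C@@H](O[Si](C)(C)C(C)(C)C)c1cccc([n+]1C/C=C/C)C[C@@](O[Si](C)(C)C(C)(C)C)(C#CCOCc1ccccc1)C1OC(=O)C(C)=C1OC.[Br-]
F2 | step 13 | N-[(E)-but-2-enyl] anhydrobase of F1 (E exocyclic C=C) | CC[C@@H](O[Si](C)(C)C(C)(C)C)C1=CC=C/C(=C\[C@@](O[Si](C)(C)C(C)(C)C)(C#CCOCc2ccccc2)C2OC(=O)C(C)=C2OC)N1C/C=C/C
F3 | step 13 | homoallylic pyridine from the 3-aza-Cope shift (C10 epimeric to the target series) | CC[C@@H](O[Si](C)(C)C(C)(C)C)c1cccc(n1)[C@@H]([C@@H](C)C=C)[C@@](O[Si](C)(C)C(C)(C)C)(C#CCOCc1ccccc1)C1OC(=O)C(C)=C1OC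
F4 | step 13 | aldehyde, C10 epimer of 34 | CC[C@@H](O[Si](C)(C)C(C)(C)C)c1cccc(n1)[C@@H]([C@@H](C)C=O)[C@@](O[Si](C)(C)C(C)(C)C)(C#CCOCc1ccccc1)C1OC(=O)C(C)=C1OC
F5 | step 15 | cis-2,6-disubstituted piperidine from hydrogenation of 36 | CC[C@@H](O[Si](C)(C)C(C)(C)C)[C@H]1CCC[C@H](N1)[C@H]1[C@H](C)[C@H](O)[C@@]2(OC(=O)C(C)=C2OC)[C@]1(O[Si](C)(C)C(C)(C)C)CCCO
F6 | step 15 | primary bromide of F5 | CC[C@@H](O[Si](C)(C)C(C)(C)C)[C@H]1CCC[C@H](N1)[C@H]1[C@H](C)[C@H](O)[C@@]2(OC(=O)C(C)=C2OC)[C@]1(O[Si](C)(C)C(C)(C)C)CCCBr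
F7 | step 6 | 2-{6-[(1R)-1-(tert-butyldimethylsilyloxy)propyl]pyridin-2-yl}-1-[(4S)-2,2-dimethyl-1,3-dioxolan-4-yl]ethan-1-one | CC[C@@H](O[Si](C)(C)C(C)(C)C)c1cccc(n1)CC(=O)[C@@H]1COC(C)(C)O1
F8 | step 6 | dichloro[3-(benzyloxy)prop-1-ynyl]cerium | Cl[Ce](Cl)C#CCOCc1ccccc1
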